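**Retrosynthetic overview**

- The target is the trans-(2S,3S) 8–12′ dehydrodimer of piceatannol. Stilbene numbering: C7 is the olefinic carbon on the catechol ring, C8 the one on the resorcinol ring, C12′ the resorcinol carbon between the two hydroxyls, O11′ a flanking hydroxyl.
- The dihydrofuran ring is cut at C3–C3a and O1–C2. This gives piceatannol ortho-quinone (two-electron-oxidised monomer, electrophilic at C8) and piceatannol (resorcinol ring as C12′/O11′ bis-nucleophile).
- Forward order: the C8–C12′ bond (sets C3) gives a para-quinone methide, then 5-exo oxa-Michael closure O11′–C7 (sets C2, trans). This dihydrofuran ring is the only ring made; all benzene rings are bought.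
- Piceatannol ortho-quinone comes from piceatannol by dehydrogenation; piceatannol comes from resveratrol by ortho-hydroxylation.

The enantiomer of TRIP, i.e. 3,3′-bis(2,4,6-triisopropylphenyl)-1,1′-binaphthyl-2,2′-diyl hydrogen phosphate, is chosen so that the (3S) centre is formed.

**Route**

Step 1
Reactants: 1 resveratrol
Product: 3 piceatannol, via piceatannol ortho-quinone 2 (not isolated)
Conditions: IBX (1.1 equiv), DMF, −20 → 0 °C, 1 h; then aq Na2S2O4, 0 °C → rt
Reagents that add atoms: IBX (2-iodoxybenzoic acid), O=C1OI(=O)(O)c2ccccc12
Why: IBX-mediated regioselective ortho-oxygenation of a phenol (aryloxy ligation to pentavalent iodine, intramolecular O-transfer to the ortho carbon) converts the most electron-rich, para-alkenyl 4′-phenol into ortho-quinone 2, which dithionite reduces in the same pot to the catechol; no stereocentre is formed and the E-alkene is untouched.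

Step 2
Reactants: 3 piceatannol
Product: 2 piceatannol ortho-quinone (cold filtered solution used at once)
Conditions: Ag2O (3 equiv), Na2SO4, EtOAc, −10 °C, dark, 3 added over 15 min; cold filtration (Celite, Ar)
Reagents that add atoms: none
Why: Classical silver oxide dehydrogenation of a catechol to its ortho-quinone; the resorcinol hydroxyls are not oxidised at this potential, slow addition of 3 to excess oxidant keeps 3 and 2 apart, and filtration gives a reagent-free solution (the DMF and iodobenzoate medium of step 1 would swamp the chiral acid, hence regeneration from purified 3); no stereocentre.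

Step 3
Reactants: 2 piceatannol ortho-quinone (1.0 equiv); 3 piceatannol (2.0 equiv)
Product: 7 (2S,3S)-2-(3,4-dihydroxyphenyl)-3-(3,5-dihydroxyphenyl)-6-[(E)-2-(3,4-dihydroxyphenyl)ethenyl]-2,3-dihydro-1-benzofuran-4-ol (target), via piceatannol phenylboronate 4 (not isolated), via quinone methide adduct 5 (not isolated), via dihydrobenzofuran boronate 6 (not isolated)
Conditions: 3, PhB(OH)2 (2.0 equiv), 4 Å MS, EtOAc/PhMe 1:1, rt, 1 h; TRIP (10 mol%, whichever enantiomer gives 3S), −40 °C, solution of 2 added over 3 h, then −20 °C, 12 h; MeOH/H2O, rt; excess 3 recovered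
Reagents that add atoms: none
Why: Proposed new method: a chiral-phosphoric-acid-catalysed formal [3+2] annulation (vinylogous Friedel–Crafts 1,6-addition, then oxa-Michael) in which the acid hydrogen-bonds the C3 carbonyl of 2, which is through-conjugated with the styryl unit so that the electrophilic site is benzylic C8, while its phosphoryl oxygen binds a resorcinol OH of 4 and delivers C12′ (the least hindered of the three electronically equivalent ring positions) to one face of C8, setting C3 as S; tautomerisation gives para-quinone methide 5, whose 5-exo-trig oxa-Michael closure by the flanking OH is reversible under the acid and settles on the trans (2S,3S) ring; the transient cyclic boronate makes the nucleophile's catechol non-oxidisable and its alkene less electron-rich, which suppresses quinone/catechol redox exchange, hetero-Diels–Alder benzodioxane formation and attack through the alkene; the closest known reaction types are chiral-phosphoric-acid-catalysed 1,6- and 1,8-additions of phenols to para-quinone methides and acid-catalysed [3+2] couplings of quinones with hydroxyarenes or 4-hydroxystyrenes to trans-2,3-dihydrobenzofurans.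

**Compound list**

1 | resveratrol, 5-[(E)-2-(4-hydroxyphenyl)ethenyl]benzene-1,3-diol | Oc1ccc(/C=C/c2cc(O)cc(O)c2)cc1 | starting material
2 | piceatannol ortho-quinone, 4-[(E)-2-(3,5-dihydroxyphenyl)ethenyl]cyclohexa-3,5-diene-1,2-dione | O=C1C=CC(/C=C/c2cc(O)cc(O)c2)=CC1=O | intermediate
3 | piceatannol, 4-[(E)-2-(3,5-dihydroxyphenyl)ethenyl]benzene-1,2-diol | Oc1cc(O)cc(/C=C/c2ccc(O)c(O)c2)c1 | intermediate
4 | piceatannol 3′,4′-O-phenylboronate, 5-[(E)-2-(2-phenyl-1,3,2-benzodioxaborol-5-yl)ethenyl]benzene-1,3-diol | Oc1cc(O)cc(/C=C/c2ccc3OB(c4ccccc4)Oc3c2)c1 | intermediate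
5 | para-quinone methide adduct, 4-{(2S)-2-(3,5-dihydroxyphenyl)-2-[2,6-dihydroxy-4-[(E)-2-(2-phenyl-1,3,2-benzodioxaborol-5-yl)ethenyl]phenyl]ethylidene}-2-hydroxycyclohexa-2,5-dien-1-one | Oc1cc(O)cc([C@H](C=C2C=CC(=O)C(O)=C2)c2c(O)cc(/C=C/c3ccc4OB(c5ccccc5)Oc4c3)cc2O)c1 | intermediate
6 | 5-[(2S,3S)-2-(3,4-dihydroxyphenyl)-4-hydroxy-6-[(E)-2-(2-phenyl-1,3,2-benzodioxaborol-5-yl)ethenyl]-2,3-dihydro-1-benzofuran-3-yl]benzene-1,3-diol | Oc1cc(O)cc([C@H]2c3c(O)cc(/C=C/c4ccc5OB(c6ccccc6)Oc5c4)cc3O[C@@H]2c2ccc(O)c(O)c2)c1 | intermediate
7 | (2S,3S)-2-(3,4-dihydroxyphenyl)-3-(3,5-dihydroxyphenyl)-6-[(E)-2-(3,4-dihydroxyphenyl)ethenyl]-2,3-dihydro-1-benzofuran-4-ol (trans) | Oc1cc(O)cc([C@H]2c3c(O)cc(/C=C/c4ccc(O)c(O)c4)cc3O[C@@H]2c2ccc(O)c(O)c2)c1 | target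

**Totals**

Total step count: 3 (two isolations; steps 2 and 3 are telescoped). Longest linear sequence: 3 (1 → 3 → 2 → 7).

**Steps most likely to fail, with fallbacks**

Step 3 (highest risk). Three things can go wrong:
- C–C bond formation at C10′ instead of C12′, which gives the regioisomeric 8–10′ dimer.
- Further reaction of 2 with the pendant, unconjugated resorcinol ring of the product, giving oligomers.
- Modest enantioselectivity, because C8 is remote from the acid binding site.

The fallback sets out from 2 and returns at 7. Solution 2 is added under the same chiral acid (its enantiomer again selected for 3S) to commercial 5-iodoresorcinol (5-iodobenzene-1,3-diol) in place of 4. This nucleophile has no alkene and no catechol, so cycloaddition, alkene attack and redox exchange are absent and no boronate is needed. The product is (2S,3S)-2-(3,4-dihydroxyphenyl)-3-(3,5-dihydroxyphenyl)-6-iodo-2,3-dihydro-1-benzofuran-4-ol F1. A Mizoroki–Heck reaction of F1 with commercial 3,4-diacetoxystyrene (Pd(OAc)2, P(o-tol)3, Et3N, degassed DMF, 80 °C) builds the E-stilbene after the ring and gives 4-[(E)-2-[(2S,3S)-2-(3,4-dihydroxyphenyl)-3-(3,5-dihydroxyphenyl)-4-hydroxy-2,3-dihydro-1-benzofuran-6-yl]ethenyl]-1,2-phenylene diacetate F2. Any acetyl scrambling onto other phenols is immaterial, because catalytic K2CO3 in degassed MeOH at 0 °C then removes all acetates to give 7.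

Step 2. Ag2O can also act as a one-electron oxidant and give phenoxyl-radical dimers, and 2 carries its own nucleophilic resorcinol ring, so it can self-condense before use. The fallback sets out from 1 and returns at 2. Resveratrol is oxidised with IBX (1.05 equiv, DMF, −20 °C) exactly as in step 1 but without the reductive quench; this is a two-electron oxygen transfer with no free phenoxyl radicals. The mixture is diluted with cold EtOAc, washed quickly with cold pH 7 phosphate buffer to remove DMF and 2-iodobenzoic acid, dried over Na2SO4 and used directly in step 3. The electrophilic half then never passes through 3; no new compound is made (F0).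

Step 1. IBX may also oxygenate the resorcinol ring, and the quinone may degrade before reduction. The fallback sets out from 1 and returns at 3. It is a whole-cell biocatalytic ortho-hydroxylation with Escherichia coli expressing the two-component flavin-dependent 4-hydroxyphenylacetate 3-monooxygenase HpaBC (glucose, phosphate buffer pH 7, 30 °C, air). The enzyme installs the 3′-hydroxyl directly by electrophilic flavin-hydroperoxide chemistry, without a quinone intermediate and without touching the resorcinol ring; no new compound is made (F0).

**Further compounds**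

F0 | step 1 | none | none
F0 | step 2 | none | none
F1 | step 3 | (2S,3S)-2-(3,4-dihydroxyphenyl)-3-(3,5-dihydroxyphenyl)-6-iodo-2,3-dihydro-1-benzofuran-4-ol | Oc1cc(O)cc([C@H]2c3c(O)cc(I)cc3O[C@@H]2c2ccc(O)c(O)c2)c1
F2 | step 3 | 4-[(E)-2-[(2S,3S)-2-(3,4-dihydroxyphenyl)-3-(3,5-dihydroxyphenyl)-4-hydroxy-2,3-dihydro-1-benzofuran-6-yl]ethenyl]-1,2-phenylene diacetate | Oc1cc(O)cc([C@H]2c3c(O)cc(/C=C/c4ccc(OC(C)=O)c(OC(C)=O)c4)cc3O[C@@H]2c2ccc(O)c(O)c2)c1
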